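The uptake of gas is an easy step to read in this flask, so I start there.

electrophile 0.10 M; gas 7.3 mM (held); time 4.0 min

    electrophile + nucleophile → acid set free + target (k1 = 1.5 M⁻¹ s⁻¹)
    nucleophile + acid set free ⇌ protonated nucleophile, settled at all times (K2 = 2.0 × 10⁵ M⁻¹)
    gas ⇌ nucleophile, rate k3*(csat - [nucleophile]) (k3 = 7.6 s⁻¹, csat = 7.3 mM)
    2 nucleophile → self-condensation product (k4 = 1.3 M⁻¹ s⁻¹)

1. part of the electrophile that has reacted at 4.0 min
2. share of the unused nucleophile that is free and not bound as protonated nucleophile, at 4.0 min

Which numbers must I know well? Not 7.6 s⁻¹: at the charge, the first step and the binding of its acid together pull [nucleophile] below 7.3 mM by about 3.95%, a shortfall that shrinks as electrophile goes. Not 2.0 × 10⁵ M⁻¹ either: 1460 protonated nucleophile stands for each free acid at saturation, which takes one further nucleophile per turn, and that is already inside that shortfall. Self-condensation costs [nucleophile] 0.250%, a smaller dent than that shortfall at the charge.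

So I freeze [nucleophile] at 7.3 mM. The first step becomes pseudo-first-order, and the quantity to carry is the frozen-nucleophile half-life of the electrophile, ln(2)/(k1·csat), 1.06 min, which contains no electrophile charge. Among the constants, that leaves k1 and csat to be known well: each percent of error in either moves this estimate by 0.19 percentage points. The run lasts 3.79 half-lives, so I commit to 92.8% reacted. With one protonated nucleophile per turn, the free share is 7.29%.

The forecast, which says “essentially all the acid is bound”, gives 92.4% and 7.29%.

The flask gives 92.5% and 7.29%. Its [nucleophile] reads 0.00707 M at 0.400 min and 0.00726 M at 4.00 min. The half-life predicts 48.2% used at 1.00 min, and this flask shows 47.0%. The neighbour flask, with a quarter of the electrophile, keeps the same 1.06 min, so I expect 7.22% left and a free share of 23.9%. The neighbour flask still holds 7.3% of its electrophile, with 23.9% of its unused nucleophile free.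

The constants used here were set for the occasion.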